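## The problem

The target (42) is two bicycles held apart by an ethylene bridge. The left half is a trans-fused 2,2-dimethyloxepane/cyclohexane (rings A and B); with its exocyclic CH2 it has the fifteen carbons of farnesol. The right half is a cis-fused decalin (rings C and D) whose ring C is a fully substituted cyclohexenone.

The left half has five contiguous stereocentres (C3', C5a', C6', C7', C9a', all S; benzoxepine numbering). The right half has three (C4a R, C8a S, C8 S; numbering of the hexahydronaphthalen-2(1H)-one). Inside each half control can be relayed: on the left from two epoxides and an E-alkene by anti additions, on the right from the ring fusion to the C8 carbinol, whose hydroxyl lies on the convex face beside H4a and H8a. The two-carbon bridge insulates the halves, so each needs its own source of absolute configuration.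

The hardest bond is C4a–C5, joining a ring-fusion methine to the quaternary CMe2 carbon next to the tetrasubstituted C3=C4 alkene. Fragile points are the two tertiary alcohols (elimination in strong acid), H4a (γ to the enone carbonyl, epimerisable through the dienol) and H8a (α to any C8 ketone intermediate).

The enabling feature is that, with a carbonyl imagined at C7, C3=C4 is its δ,ε double bond and C4a–C5 its β,γ bond: the retron of an oxy-Cope rearrangement. The cis relation of H4a and H8a is what a bicyclo[2.2.2]octene imposes on such a shift. The oxygen at C8 next to C7, the C2 oxygen and the C4 carbon branch map onto a masked o-benzoquinone from isovanillin.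

## Retrosynthesis

**Bridge and last operations (42 ⇒ 39 ⇒ 38 ⇒ 27 + 36).** The C2 carbonyl is carried as a PMB-protected allylic alcohol and the left-half hydroxyls as TMS ethers (39), so ring C has no carbonyl while ring D and the bridge are worked on. The central bridge bond is cut as an alkene (38), made by Julia–Kocienski olefination of enal 27 with sulfone 36. Cutting next to ring C would need C–C bond formation at a tetrasubstituted sp2 carbon. Cutting next to ring B would need it at a methine between two quaternary carbons. The middle cut gives an aldehyde carbon that is the formyl carbon of isovanillin and a sulfone carbon that is C1 of farnesol. The forward reaction must tolerate a free tertiary alcohol and be followed by a reduction that spares the tetrasubstituted alkene.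

**Ring D carbinol (27 ⇒ 26 ⇒ 25 ⇒ 24).** The C8 carbinol (target numbering) is traced to ketone 24 through exocyclic alkene 25. Direct methyl addition to 24 is rejected: a carbon nucleophile would enter from the convex face and put the hydroxyl on the concave face, the epimer of 42. Installing CH2 first and oxygen second (hydration of 25) lets the convex-face preference work in the right sense. The hydration must also pass by the tetrasubstituted alkene.

**Removal of the C7 oxygen (24 ⇒ 23 ⇒ 22 ⇒ 21 ⇒ 19).** Ketone 24 comes from dimethyl ketal 23, and the C7 methylene from the ring D ketone of 19 via enol triflate 21 (made through sodium enolate 20) and alkene 22. A hydrazone route is excluded because the α-alkoxy groups would eliminate. The C7 ketone is the price of the key step; three dependable steps pay it. The ketal hydrolysis must spare the cyclic acetal that masks the aldehyde.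

**Key disconnection (19 ⇒ 16).** The C4a–C5 bond and ring D are cut by a retro-oxy-Cope step to the 2-(2-methylprop-1-enyl)bicyclo[2.2.2]oct-5-en-2-ol 16. This replaces an intermolecular attack on a neopentyl carbon by an intramolecular [3,3] shift. It also makes the cis fusion a consequence of the bicycle. The forward step needs the alkenyl group syn to the etheno bridge.

**Carbinol and absolute configuration (16 ⇒ 13 + 14; 13 ⇒ 12 ⇒ 9 + 10).** The alkenyl group is added to ketone 13 as the Grignard reagent from bromide 14. Ketone 13 is obtained from racemic 9 by a sulfoximine resolution with 10 (adduct 12), since the cycloaddition that creates the bicycle starts from achiral partners.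

**Bicycle and arene (9 ⇒ 8 + 3; 8 ⇒ 7 ⇒ 6 ⇒ 5 ⇒ 4; 3 ⇒ 1 + 2).** Bicycle 9 is the Diels–Alder adduct of masked o-benzoquinone 8 with enol ether 3. A ketene acetal would deliver the ring C carbon at the ketone level, but it does not survive methanol and acetic acid. The allylic ketal it would leave after the rearrangement is also more labile than the ring D ketal, so a free enone would accompany every later step. A vinyl ether leaves an ether that is inert until the last step. Dienone 8 comes from phenol 7, which is isovanillin (4) after ortho-bromination (5), methylation (6) and acetalisation. The acetal keeps the formyl carbon at the oxidation level needed for the union.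

**Left half (36 ⇒ 35 ⇒ 34 ⇒ 32 ⇒ 31 ⇒ 30 ⇒ 29 ⇒ 28).** Sulfone 36 is traced through sulfone diol 35 and sulfide 34 to triol 32 and cyclic carbonate 31. In 31 the O1'–C2', C5a'–C6' and C7'–O bonds are cut together, back to bis-epoxide 30. Compound 30 is farnesyl carbonate 29 after twofold asymmetric epoxidation, and 29 is farnesol (28). This turns five stereocentres into two catalyst-controlled epoxidations. It requires the 2,3-alkene to survive epoxidation and then act as the π-nucleophile.

## Roads not taken

**Alternative 1:** Ring A is cut at the O1'–C9a' bond. In the forward sense a peracid converts decalone ketal A1 into the trans-fused oxepanone A2, the ring-fusion methine migrating to oxygen with retention.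
- Merits: regiochemistry and retention are dependable, and A1 descends from the enantioenriched Wieland–Miescher ketone family, so the trans fusion and quaternary methyl are secure without a cascade.
- Weak points: A2 has neither the gem-dimethyl group nor the C3' hydroxyl. Turning a lactone carbonyl into a CMe2–O ether opens the ring and needs a tertiary etherification to close it again. The neighbouring hydroxyl would be set in a seven-membered ring with little bias. Ring B still needs its methyl carbinol and side chain. Rings C and D are not addressed.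
- Comparison: for the ring fusion alone A2 is at least as safe as the cascade used here (30 to 31). The chosen plan sets against this a left half with all five stereocentres four steps from farnesol, and a key step aimed at the harder right half.

**Alternative 2:** The O1'–C2', C5a'–C6' and C7'–O bonds are cut at once. A Lewis acid turns bis-epoxy ester A3 into hydroxy lactone A4 by epoxonium formation, alkene capture and lactone termination.
- Merits: two rings and five stereocentres from an acyclic chain in one step. The homoallylic ester leaves the participating alkene more nucleophilic than the allylic carbonate of 30, and lactone termination is well founded. In this respect A4 is the better cascade product.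
- Weak points: the strategic step solves the easier half. A4 carries both bridge carbons, so the union would fall on C4 of ring C, a tetrasubstituted sp2 carbon beside C4a. The cis-decalin and its C4a–C5 bond remain unsolved.
- Comparison: the chosen plan borrows the same logic for its own left half. What it sets against A4 is a one-carbon handle that meets the isovanillin-derived aldehyde in a plain olefination, and a key step spent on the bond that is hardest to make.

**Alternative 3:** Rings C and D are cut at the C4a–C8a and C1–C2 bonds. Triene A5, with the left half already attached, would close both rings by intramolecular Diels–Alder reaction to cycloadduct A6.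
- Merits: convergent and late. A6 has the ketone at C8 and oxygen at C2 exactly where needed, and C7 is a methylene from the start. That redox economy is a real advantage over the three steps spent here on deoxygenation.
- Weak points: the diene is tetrasubstituted and carries the quaternary tether carbon on its terminus, so the s-cis form is strained. The cis fusion rests on a modest endo/exo preference. The remote left-half stereocentres cannot steer the facial sense, so two diastereomers are expected at the most valuable stage. A5 itself needs a geometrically defined silyloxy diene.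
- Comparison: on paper A6 is shorter and more convergent. The chosen plan offers in return a cis fusion and a C4a–C5 bond that follow from the mechanism, and a resolution done early on a cheap intermediate.

Key step: step 9

Remark: which of the two sulfoximine adducts of step 6 contains the (1S,4S,7S) bicycle cannot be predicted and is to be assigned by crystallography; either enantiomer of reagent 10 serves.

Remark: the ether-bearing carbon C7 of 9 is assumed endo (syn to C5=C6); it becomes the C2 carbonyl of 42, so its configuration has no consequence.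

Abbreviations: PMB = 4-methoxybenzyl; cod = cycloocta-1,5-diene; SPhos = 2-dicyclohexylphosphino-2',6'-dimethoxybiphenyl; PPTS = pyridinium 4-toluenesulfonate; dpm = 2,2,6,6-tetramethylheptane-3,5-dionate; DIAD = diisopropyl azodicarboxylate; DDQ = 2,3-dichloro-5,6-dicyano-1,4-benzoquinone.

## Route

Step 1
Reactants: 1 4-methoxybenzyl alcohol; 2 vinyl acetate
Product: 3 4-methoxybenzyl vinyl ether
Conditions: [IrCl(cod)]2 (1 mol %), Na2CO3 (0.6 equiv), toluene, 100 °C
Reagents that add atoms: none
Why: Iridium-catalysed transfer vinylation of an alcohol by vinyl acetate, established for benzylic alcohols; the carbonate keeps the medium basic so the acid-labile enol ether survives.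

Step 2
Reactants: 4 isovanillin
Product: 5 2-bromo-3-hydroxy-4-methoxybenzaldehyde
Conditions: Br2, NaOAc, Fe powder (cat.), AcOH, rt
Reagents that add atoms: bromine, BrBr
Why: Electrophilic aromatic bromination; the phenol directs to its one free ortho position, C2 between OH and CHO, the known outcome for isovanillin.

Step 3
Reactants: 5 2-bromo-3-hydroxy-4-methoxybenzaldehyde
Product: 6 3-hydroxy-4-methoxy-2-methylbenzaldehyde
Conditions: MeB(OH)2, Pd(OAc)2 (5 mol %), SPhos (10 mol %), K3PO4, toluene/H2O, 100 °C
Reagents that add atoms: methylboronic acid, CB(O)O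
Why: Suzuki–Miyaura methylation; the bulky biarylphosphine copes with the di-ortho-substituted bromide and the phenol is carried as its phenoxide.

Step 4
Reactants: 6 3-hydroxy-4-methoxy-2-methylbenzaldehyde
Product: 7 3-(1,3-dioxolan-2-yl)-6-methoxy-2-methylphenol
Conditions: ethane-1,2-diol, TsOH·H2O (cat.), toluene, reflux, Dean–Stark
Reagents that add atoms: ethane-1,2-diol, OCCO
Why: Acid-catalysed acetalisation with azeotropic removal of water; the cyclic acetal survives oxidant, organometallics, KH and hydrogenation and outlasts a dimethyl ketal in step 13.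

Step 5
Reactants: 7 3-(1,3-dioxolan-2-yl)-6-methoxy-2-methylphenol; 3 4-methoxybenzyl vinyl ether
Product: 9 rac-(1S,4S,7S)-6-(1,3-dioxolan-2-yl)-3,3-dimethoxy-7-[(4-methoxybenzyl)oxy]-1-methylbicyclo[2.2.2]oct-5-en-2-one, via masked o-benzoquinone 8 (not isolated)
Conditions: PhI(OAc)2 (1.2 equiv), NaHCO3, MeOH, 3 (5 equiv), slow addition of 7, 0 °C → rt
Reagents that add atoms: methanol, CO
Why: Oxidative dearomatisation of a 2-methoxyphenol in methanol gives o-quinone monoketal 8, trapped as it forms by the excess enol ether in an inverse-electron-demand Diels–Alder reaction, a known pairing for alkyl vinyl ethers. The nucleophilic CH2 of the enol ether bonds to C5 of the dienone and the oxygen-bearing carbon to the methyl-bearing C2; the endo mode places the ether syn to the new double bond. NaHCO3 buffers the acetic acid so that acetal and enol ether are not solvolysed.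

Step 6
Reactants: 9 rac-bicyclic ketone; 10 (S)-N,S-dimethyl-S-phenylsulfoximine
Product: 12 (1S,2R,4S,7S)-6-(1,3-dioxolan-2-yl)-3,3-dimethoxy-7-[(4-methoxybenzyl)oxy]-1-methyl-2-{[(S)-N-methyl-S-phenylsulfonimidoyl]methyl}bicyclo[2.2.2]oct-5-en-2-ol, via lithiated sulfoximine 11 (not isolated)
Conditions: n-BuLi, THF, −78 °C; then 9, −78 °C; aq. NH4Cl; chromatography on silica gel
Reagents that add atoms: none
Why: Johnson sulfoximine resolution: the lithiated sulfoximine adds to the non-enolisable ketone from the face of the C5=C6 bridge. The two β-hydroxysulfoximines differ in the configuration of the whole bicycle relative to sulfur and should separate on silica gel; the one built on the (1S,4S,7S) ketone is taken on.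

Step 7
Reactants: 12 β-hydroxysulfoximine
Product: 13 (1S,4S,7S)-6-(1,3-dioxolan-2-yl)-3,3-dimethoxy-7-[(4-methoxybenzyl)oxy]-1-methylbicyclo[2.2.2]oct-5-en-2-one
Conditions: toluene, 110 °C
Reagents that add atoms: none
Why: β-Hydroxysulfoximines revert thermally to ketone and sulfoximine (retro-addition); nothing else in 12 is heat-sensitive at this temperature and 10 is recovered.

Step 8
Reactants: 13 (1S,4S,7S)-bicyclic ketone; 14 1-bromo-2-methylprop-1-ene
Product: 16 (1S,2R,4S,7S)-6-(1,3-dioxolan-2-yl)-3,3-dimethoxy-7-[(4-methoxybenzyl)oxy]-1-methyl-2-(2-methylprop-1-en-1-yl)bicyclo[2.2.2]oct-5-en-2-ol, via isobutenylmagnesium bromide 15 (not isolated)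
Conditions: Mg, I2 (cat.), THF, 50 °C; then 13, THF, −78 → 0 °C; aq. NH4Cl
Reagents that add atoms: none
Why: Grignard 1,2-addition to a ketone without α-hydrogens. Attack comes from the face of the sp2 bridge C5=C6, less hindered than the face flanked by the C7–H and C8–H bonds, as is general for bicyclo[2.2.2]oct-5-en-2-ones; the alkenyl group therefore ends up syn to the etheno bridge (C2 R).

Step 9
Reactants: 16 bicyclo[2.2.2]octenol
Product: 19 (4aR,7S,8aS)-5-(1,3-dioxolan-2-yl)-1,1-dimethoxy-7-[(4-methoxybenzyl)oxy]-4,4,6-trimethyl-3,4,4a,7,8,8a-hexahydronaphthalen-2(1H)-one, via potassium alkoxide 17 (not isolated), via potassium enolate 18 (not isolated)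
Conditions: KH (3 equiv), 18-crown-6 (3 equiv), THF, 0 → 50 °C; then aq. NH4Cl, −78 °C
Reagents that add atoms: none
Why: KH with 18-crown-6 turns 16 into the free potassium alkoxide 17, whose anionic oxy-Cope ([3,3]-sigmatropic) rearrangement is the known route from 2-alkenylbicyclo[2.2.2]oct-5-en-2-ols of masked o-benzoquinone origin to cis-decalins. The C1–C2 bond, weakened by the adjacent oxyanion, breaks while the CMe2 terminus of the alkenyl group bonds to C5 of the etheno bridge; the double bond moves to C1=C6 (the tetrasubstituted ring C alkene) and enolate 18 of the ring D ketone results. Ring D closes as a six-membered ring by this intramolecular bond formation through the boat-like six-atom array that the bicycle holds fixed, so no intermolecular approach to the neopentyl carbon is needed. The one new stereocentre, C4a of 19, is set by the bicycle: the alkenyl group lies over the face of C5 turned towards the C2–C3 bridge, the new bond is cis to the C4–C3 bond, and the fusion is cis by necessity, (4aR) following from (1S,4S) in 13. The step needs the alkenyl group syn to the etheno bridge, which step 8 provides. It also needs the [3,3] path to win over retro-addition and [1,3] shift; both carbons flanking the carbinol are quaternary, the enolate is stabilised and strain is released. Bonding at the fully substituted terminus is slow, hence the warming to 50 °C. Cold protonation gives 19, in which neither ring-fusion hydrogen is α to the carbonyl.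

Step 10
Reactants: 19 cis-fused ketone
Product: 21 (4aR,7S,8aS)-5-(1,3-dioxolan-2-yl)-1,1-dimethoxy-7-[(4-methoxybenzyl)oxy]-4,4,6-trimethyl-1,4,4a,7,8,8a-hexahydronaphthalen-2-yl trifluoromethanesulfonate, via sodium enolate 20 (not isolated)
Conditions: NaN(SiMe3)2, THF, −78 °C; then PhNTf2, −78 → 0 °C; aq. NH4Cl
Reagents that add atoms: N-phenylbis(trifluoromethanesulfonimide), O=S(=O)(N(c1ccccc1)S(=O)(=O)C(F)(F)F)C(F)(F)F
Why: Regiospecific enol triflate formation from the isolated ketone: the only α-hydrogens are on C3, so the sodium amide gives the C2–C3 sodium enolate 20, which the triflimide sulfonylates on oxygen. Neither ring-fusion hydrogen is acidic here, so the cis fusion is not at risk.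

Step 11
Reactants: 21 enol triflate
Product: 22 (4aR,7S,8aS)-5-(1,3-dioxolan-2-yl)-1,1-dimethoxy-7-[(4-methoxybenzyl)oxy]-4,4,6-trimethyl-1,4,4a,7,8,8a-hexahydronaphthalene
Conditions: Pd(OAc)2 (5 mol %), PPh3 (10 mol %), HCO2H, Bu3N, DMF, 60 °C
Reagents that add atoms: none
Why: Palladium-catalysed formate reduction of an enol triflate (oxidative addition, formate exchange, decarboxylation, reductive elimination); the amine-buffered medium leaves ketal, acetal and PMB ether untouched.

Step 12
Reactants: 22 ring D alkene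
Product: 23 (4aR,7S,8aS)-5-(1,3-dioxolan-2-yl)-1,1-dimethoxy-7-[(4-methoxybenzyl)oxy]-4,4,6-trimethyl-1,2,3,4,4a,7,8,8a-octahydronaphthalene
Conditions: H2 (1 atm), PtO2, EtOAc, rt
Reagents that add atoms: none
Why: Heterogeneous hydrogenation of the cis-disubstituted C2=C3 alkene; the tetrasubstituted C5=C6 alkene is inert here and platinum at 1 atm does not cleave the benzylic ether.

Step 13
Reactants: 23 dimethyl ketal
Product: 24 (4aR,7S,8aS)-5-(1,3-dioxolan-2-yl)-7-[(4-methoxybenzyl)oxy]-4,4,6-trimethyl-3,4,4a,7,8,8a-hexahydronaphthalen-1(2H)-one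
Conditions: PPTS (0.2 equiv), acetone/H2O (10:1), rt
Reagents that add atoms: water, O
Why: Acid-catalysed ketal hydrolysis; an acyclic dimethyl ketal of a ketone is cleaved far faster than a cyclic acetal of an aldehyde, so the dioxolane should remain. The mild acid at room temperature also avoids enolisation towards H8a.

Step 14
Reactants: 24 ring D ketone
Product: 25 (4aR,7S,8aS)-5-(1,3-dioxolan-2-yl)-7-[(4-methoxybenzyl)oxy]-4,4,6-trimethyl-1-methylidene-1,2,3,4,4a,7,8,8a-octahydronaphthalene
Conditions: Cp2TiMe2, toluene, 70 °C, dark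
Reagents that add atoms: dimethyltitanocene, [Ti+4].[CH3-].[CH3-].c1cc[cH-]c1.c1cc[cH-]c1
Why: Petasis methylenation: Cp2TiMe2 loses methane to give Cp2Ti=CH2, which olefinates the hindered ketone without base, so H8a, now α to the carbonyl, is not epimerised as it might be by a phosphorus ylide.

Step 15
Reactants: 25 exocyclic alkene
Product: 26 (1S,4aR,7S,8aS)-5-(1,3-dioxolan-2-yl)-7-[(4-methoxybenzyl)oxy]-1,4,4,6-tetramethyl-1,2,3,4,4a,7,8,8a-octahydronaphthalen-1-ol
Conditions: Mn(dpm)3 (10 mol %), PhSiH3, O2 (1 atm), i-PrOH/CH2Cl2, 0 °C → rt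
Reagents that add atoms: dioxygen, O=O
Why: Mukaiyama hydration: hydrogen-atom transfer from the Mn–H species formed from Mn(dpm)3 and PhSiH3 to the 1,1-disubstituted alkene, capture of the tertiary radical by O2, reduction of the peroxide by silane; the tetrasubstituted alkene does not accept the hydrogen atom. O2 should add to the planar C1 radical from the convex face of the cis-decalin, the side of H4a and H8a, giving the (1S) carbinol with the hydroxyl where 42 has it. A methyl nucleophile added to 24 would use the same face and give the epimer, hence carbon first and oxygen second.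

Step 16
Reactants: 26 tertiary alcohol
Product: 27 (3S,4aS,5S,8aR)-5-hydroxy-3-[(4-methoxybenzyl)oxy]-2,5,8,8-tetramethyl-3,4,4a,5,6,7,8,8a-octahydronaphthalene-1-carbaldehyde
Conditions: TsOH·H2O (0.1 equiv), acetone/H2O (10:1), 40 °C
Reagents that add atoms: water, O
Why: Acid-catalysed hydrolysis of the vinylogous dioxolane under conditions a little stronger than in step 13; the tertiary alcohol and the allylic ether tolerate dilute sulfonic acid, the more so once the alkene is conjugated to the aldehyde.

Step 17
Reactants: 28 (2E,6E)-farnesol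
Product: 29 tert-butyl (2E,6E)-3,7,11-trimethyldodeca-2,6,10-trien-1-yl carbonate
Conditions: Boc2O, 1-methylimidazole, toluene, rt
Reagents that add atoms: di-tert-butyl dicarbonate, CC(C)(C)OC(=O)OC(=O)OC(C)(C)C
Why: Acylation of the primary allylic alcohol under nucleophilic catalysis; the carbonate deactivates the 2,3-alkene in step 18 and is the terminating nucleophile in step 19.

Step 18
Reactants: 29 farnesyl carbonate
Product: 30 tert-butyl {(2E)-5-[(2S,3S)-3-{2-[(2S)-3,3-dimethyloxiran-2-yl]ethyl}-3-methyloxiran-2-yl]-3-methylpent-2-en-1-yl} carbonate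
Conditions: L-fructose-derived Shi ketone (0.6 equiv), Oxone (2KHSO5·KHSO4·K2SO4), K2CO3, Bu4NHSO4 (cat.), MeCN/dimethoxymethane/aq. Na2B4O7 buffer, 0 °C
Reagents that add atoms: potassium peroxymonosulfate, [K+].[O-]S(=O)(=O)OO
Why: Shi epoxidation: the chiral dioxirane epoxidises the two electron-rich trisubstituted alkenes (6,7 and 10,11) to the (S)-configured epoxides, the mirror image of what the D-fructose catalyst gives. The 2,3-alkene, deactivated by the allylic carbonate, is left; all three stereocentres are catalyst-controlled.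

Step 19
Reactants: 30 bis-epoxide
Product: 31 cyclic carbonate of triol 32 (1,3-dioxan-2-one spanning the C6 CH2O group and the C7 oxygen; free 3-hydroxyl)
Conditions: BF3·OEt2 (1.1 equiv), CH2Cl2, −78 → −40 °C; aq. NaHCO3
Reagents that add atoms: none
Why: Lewis-acid-initiated epoxide/alkene cascade of the kind used for oxepane-fused terpenoids: BF3 activates the terminal epoxide and the oxygen of the 6,7-epoxide attacks its CMe2 carbon (7-endo, favoured at the tertiary carbon) to give a bicyclic epoxonium ion. The 2,3-alkene opens this at the methyl-bearing carbon with inversion through a chair (ring B), and the carbonate carbonyl captures the tertiary cation anti to the new C–C bond with loss of 2-methylpropene. The anti additions across E-epoxide and E-alkene give the trans ring fusion, axial methyls at C5a and C7, and equatorial CH2O and tertiary oxygen.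

Step 20
Reactants: 31 cyclic carbonate
Product: 32 (3S,5aS,6R,7S,9aS)-6-(hydroxymethyl)-2,2,5a,7-tetramethyldecahydro-1-benzoxepine-3,7-diol
Conditions: K2CO3, MeOH, rt
Reagents that add atoms: none
Why: Base-catalysed transesterification of the cyclic carbonate by methanol.

Step 21
Reactants: 32 triol; 33 1-phenyl-1H-tetrazole-5-thiol
Product: 34 (3S,5aS,6S,7S,9aS)-2,2,5a,7-tetramethyl-6-{[(1-phenyl-1H-tetrazol-5-yl)sulfanyl]methyl}decahydro-1-benzoxepine-3,7-diol
Conditions: PPh3, DIAD, THF, 0 °C → rt
Reagents that add atoms: none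
Why: Mitsunobu thioetherification; the acidic thiol is delivered to the primary hydroxyl, while the neopentyl-type secondary and the tertiary hydroxyl are too hindered to be activated.

Step 22
Reactants: 34 sulfide
Product: 35 (3S,5aS,6S,7S,9aS)-2,2,5a,7-tetramethyl-6-{[(1-phenyl-1H-tetrazol-5-yl)sulfonyl]methyl}decahydro-1-benzoxepine-3,7-diol
Conditions: (NH4)6Mo7O24·4H2O (10 mol %), 30% H2O2, EtOH, 0 °C → rt
Reagents that add atoms: hydrogen peroxide, OO
Why: Molybdate-catalysed oxidation of sulfide to sulfone; the free alcohols and the ether are inert.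

Step 23
Reactants: 35 sulfone diol
Product: 36 1-phenyl-5-({[(3S,5aS,6S,7S,9aS)-2,2,5a,7-tetramethyl-3,7-bis(trimethylsilyloxy)decahydro-1-benzoxepin-6-yl]methyl}sulfonyl)-1H-tetrazole
Conditions: Me3SiOTf, 2,6-lutidine, CH2Cl2, −78 → 0 °C
Reagents that add atoms: trimethylsilyl trifluoromethanesulfonate, C[Si](C)(C)OS(=O)(=O)C(F)(F)F
Why: Silylation of the secondary and tertiary hydroxyls by the silyl triflate; an unprotected C7 alkoxide would sit three carbons from sulfur and could attack the tetrazole in step 24. TMS ethers come off in the last step under very mild acid.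

Step 24
Reactants: 36 bis-silyl sulfone; 27 enal
Product: 38 (1S,4aR,7S,8aS)-7-[(4-methoxybenzyl)oxy]-1,4,4,6-tetramethyl-5-{(E)-2-[(3S,5aS,6S,7S,9aS)-2,2,5a,7-tetramethyl-3,7-bis(trimethylsilyloxy)decahydro-1-benzoxepin-6-yl]ethenyl}-1,2,3,4,4a,7,8,8a-octahydronaphthalen-1-ol, via potassium sulfonyl carbanion 37 (not isolated)
Conditions: KN(SiMe3)2 (1.05 equiv per 36), THF, −78 °C; then 27, −78 °C → rt; aq. NH4Cl
Reagents that add atoms: none
Why: Julia–Kocienski olefination: the metallated tetrazolyl sulfone adds to the aldehyde and Smiles rearrangement with loss of SO2 and tetrazolone gives the alkene, whose geometry is irrelevant. The hindered tertiary alcohol of 27 is a weaker acid than the sulfone and is left free.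

Step 25
Reactants: 38 diene
Product: 39 (1S,4aR,7S,8aS)-7-[(4-methoxybenzyl)oxy]-1,4,4,6-tetramethyl-5-{2-[(3S,5aS,6S,7S,9aS)-2,2,5a,7-tetramethyl-3,7-bis(trimethylsilyloxy)decahydro-1-benzoxepin-6-yl]ethyl}-1,2,3,4,4a,7,8,8a-octahydronaphthalen-1-ol
Conditions: 2-nitrobenzenesulfonylhydrazide (10 equiv), Et3N, CH2Cl2, rt
Reagents that add atoms: none
Why: Diimide, generated from the sulfonylhydrazide, reduces the disubstituted alkene by concerted syn hydrogen transfer. It does not touch the tetrasubstituted alkene, gives no 1,4-addition to the diene and, unlike H2 over Pd/C, leaves the PMB ether and allylic C–O bond intact.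

Step 26
Reactants: 39 protected precursor
Product: 42 target, via allylic alcohol 40 (not isolated), via bis-silyl enone 41 (not isolated)
Conditions: DDQ (3 equiv), CH2Cl2/pH 7 buffer (10:1), 0 °C → rt; then citric acid, MeOH, rt
Reagents that add atoms: none
Why: DDQ removes the PMB group by hydride abstraction and hydrolysis, and a further equivalent oxidises the liberated allylic alcohol 40, activated by the electron-rich tetrasubstituted alkene, to enone 41 (the classical DDQ oxidation of allylic alcohols). The buffer keeps H4a from epimerising, and citric acid in methanol then cleaves both TMS ethers without endangering the tertiary alcohols.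

## Compound list

1 | 4-methoxybenzyl alcohol | COc1ccc(CO)cc1 | starting material
2 | vinyl acetate | C=COC(C)=O | starting material
3 | 4-methoxybenzyl vinyl ether (1-[(ethenyloxy)methyl]-4-methoxybenzene) | C=COCc1ccc(OC)cc1 | intermediate
4 | isovanillin (3-hydroxy-4-methoxybenzaldehyde) | COc1ccc(C=O)cc1O | starting material
5 | 2-bromo-3-hydroxy-4-methoxybenzaldehyde | COc1ccc(C=O)c(Br)c1O | intermediate
6 | 3-hydroxy-4-methoxy-2-methylbenzaldehyde | COc1ccc(C=O)c(C)c1O | intermediate
7 | 3-(1,3-dioxolan-2-yl)-6-methoxy-2-methylphenol | COc1ccc(C2OCCO2)c(C)c1O | intermediate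
8 | 3-(1,3-dioxolan-2-yl)-6,6-dimethoxy-2-methylcyclohexa-2,4-dien-1-one (masked o-benzoquinone) | O=C1C(C)=C(C2OCCO2)C=CC1(OC)OC | intermediate (not isolated)
9 | rac-(1S,4S,7S)-6-(1,3-dioxolan-2-yl)-3,3-dimethoxy-7-[(4-methoxybenzyl)oxy]-1-methylbicyclo[2.2.2]oct-5-en-2-one (ether syn to C5=C6; racemate, one enantiomer drawn) | C[C@]12C(C3OCCO3)=C[C@H](C[C@@H]1OCc4ccc(OC)cc4)C(OC)(OC)C2=O | intermediate
10 | (S)-N,S-dimethyl-S-phenylsulfoximine | C[S@@](=O)(=NC)c1ccccc1 | starting material
11 | (S)-S-(lithiomethyl)-N-methyl-S-phenylsulfoximine | [Li]C[S@@](=O)(=NC)c1ccccc1 | intermediate (not isolated)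
12 | (1S,2R,4S,7S)-6-(1,3-dioxolan-2-yl)-3,3-dimethoxy-7-[(4-methoxybenzyl)oxy]-1-methyl-2-{[(S)-N-methyl-S-phenylsulfonimidoyl]methyl}bicyclo[2.2.2]oct-5-en-2-ol (sulfoximinylmethyl syn to C5=C6) | C[C@]12C(C3OCCO3)=C[C@H](C[C@@H]1OCc4ccc(OC)cc4)C(OC)(OC)[C@@]2(O)C[S@@](=O)(=NC)c5ccccc5 | intermediate
13 | (1S,4S,7S)-6-(1,3-dioxolan-2-yl)-3,3-dimethoxy-7-[(4-methoxybenzyl)oxy]-1-methylbicyclo[2.2.2]oct-5-en-2-one (single enantiomer) | C[C@]12C(C3OCCO3)=C[C@H](C[C@@H]1OCc4ccc(OC)cc4)C(OC)(OC)C2=O | intermediate
14 | 1-bromo-2-methylprop-1-ene | CC(C)=CBr | starting material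
15 | 2-methylprop-1-enylmagnesium bromide | CC(C)=C[Mg]Br | intermediate (not isolated)
16 | (1S,2R,4S,7S)-6-(1,3-dioxolan-2-yl)-3,3-dimethoxy-7-[(4-methoxybenzyl)oxy]-1-methyl-2-(2-methylprop-1-en-1-yl)bicyclo[2.2.2]oct-5-en-2-ol (alkenyl syn to C5=C6) | C[C@]12C(C3OCCO3)=C[C@H](C[C@@H]1OCc4ccc(OC)cc4)C(OC)(OC)[C@@]2(O)C=C(C)C | intermediate
17 | potassium alkoxide of 16 | C[C@]12C(C3OCCO3)=C[C@H](C[C@@H]1OCc4ccc(OC)cc4)C(OC)(OC)[C@@]2([O-])C=C(C)C.[K+] | intermediate (not isolated)
18 | potassium enolate of 19 (C2–C3 enolate) | CC1=C(C3OCCO3)[C@@H]2[C@H](C[C@@H]1OCc4ccc(OC)cc4)C(OC)(OC)C([O-])=CC2(C)C.[K+] | intermediate (not isolated)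
19 | (4aR,7S,8aS)-5-(1,3-dioxolan-2-yl)-1,1-dimethoxy-7-[(4-methoxybenzyl)oxy]-4,4,6-trimethyl-3,4,4a,7,8,8a-hexahydronaphthalen-2(1H)-one (cis-fused; ether cis to H4a and H8a) | CC1=C(C3OCCO3)[C@@H]2[C@H](C[C@@H]1OCc4ccc(OC)cc4)C(OC)(OC)C(=O)CC2(C)C | intermediate
20 | sodium enolate of 19 (C2–C3 enolate) | CC1=C(C3OCCO3)[C@@H]2[C@H](C[C@@H]1OCc4ccc(OC)cc4)C(OC)(OC)C([O-])=CC2(C)C.[Na+] | intermediate (not isolated)
21 | (4aR,7S,8aS)-5-(1,3-dioxolan-2-yl)-1,1-dimethoxy-7-[(4-methoxybenzyl)oxy]-4,4,6-trimethyl-1,4,4a,7,8,8a-hexahydronaphthalen-2-yl trifluoromethanesulfonate | CC1=C(C3OCCO3)[C@@H]2[C@H](C[C@@H]1OCc4ccc(OC)cc4)C(OC)(OC)C(OS(=O)(=O)C(F)(F)F)=CC2(C)C | intermediate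
22 | (4aR,7S,8aS)-5-(1,3-dioxolan-2-yl)-1,1-dimethoxy-7-[(4-methoxybenzyl)oxy]-4,4,6-trimethyl-1,4,4a,7,8,8a-hexahydronaphthalene | CC1=C(C3OCCO3)[C@@H]2[C@H](C[C@@H]1OCc4ccc(OC)cc4)C(OC)(OC)C=CC2(C)C | intermediate
23 | (4aR,7S,8aS)-5-(1,3-dioxolan-2-yl)-1,1-dimethoxy-7-[(4-methoxybenzyl)oxy]-4,4,6-trimethyl-1,2,3,4,4a,7,8,8a-octahydronaphthalene | CC1=C(C3OCCO3)[C@@H]2[C@H](C[C@@H]1OCc4ccc(OC)cc4)C(OC)(OC)CCC2(C)C | intermediate
24 | (4aR,7S,8aS)-5-(1,3-dioxolan-2-yl)-7-[(4-methoxybenzyl)oxy]-4,4,6-trimethyl-3,4,4a,7,8,8a-hexahydronaphthalen-1(2H)-one | CC1=C(C3OCCO3)[C@@H]2[C@H](C[C@@H]1OCc4ccc(OC)cc4)C(=O)CCC2(C)C | intermediate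
25 | (4aR,7S,8aS)-5-(1,3-dioxolan-2-yl)-7-[(4-methoxybenzyl)oxy]-4,4,6-trimethyl-1-methylidene-1,2,3,4,4a,7,8,8a-octahydronaphthalene | CC1=C(C3OCCO3)[C@@H]2[C@H](C[C@@H]1OCc4ccc(OC)cc4)C(=C)CCC2(C)C | intermediate
26 | (1S,4aR,7S,8aS)-5-(1,3-dioxolan-2-yl)-7-[(4-methoxybenzyl)oxy]-1,4,4,6-tetramethyl-1,2,3,4,4a,7,8,8a-octahydronaphthalen-1-ol (hydroxyl cis to H4a and H8a) | CC1=C(C3OCCO3)[C@@H]2[C@H](C[C@@H]1OCc4ccc(OC)cc4)[C@@](C)(O)CCC2(C)C | intermediate
27 | (3S,4aS,5S,8aR)-5-hydroxy-3-[(4-methoxybenzyl)oxy]-2,5,8,8-tetramethyl-3,4,4a,5,6,7,8,8a-octahydronaphthalene-1-carbaldehyde | CC1=C(C=O)[C@@H]2[C@H](C[C@@H]1OCc3ccc(OC)cc3)[C@@](C)(O)CCC2(C)C | intermediate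
28 | (2E,6E)-farnesol | CC(C)=CCC/C(C)=C/CC/C(C)=C/CO | starting material
29 | tert-butyl (2E,6E)-3,7,11-trimethyldodeca-2,6,10-trien-1-yl carbonate | CC(C)=CCC/C(C)=C/CC/C(C)=C/COC(=O)OC(C)(C)C | intermediate
30 | tert-butyl {(2E)-5-[(2S,3S)-3-{2-[(2S)-3,3-dimethyloxiran-2-yl]ethyl}-3-methyloxiran-2-yl]-3-methylpent-2-en-1-yl} carbonate ((6S,7S,10S)-bis-epoxide) | CC1(C)O[C@H]1CC[C@]2(C)O[C@H]2CC/C(C)=C/COC(=O)OC(C)(C)C | intermediate
31 | cyclic carbonate of 32 (1,3-dioxan-2-one across C6–CH2O and C7–O; 3-OH free; trans ring fusion; (3S,5aS,6R,7S,9aS) in the numbering of 32) | O=C1OC[C@H]2[C@]3(C)CC[C@H](O)C(C)(C)O[C@H]3CC[C@]2(C)O1 | intermediate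
32 | (3S,5aS,6R,7S,9aS)-6-(hydroxymethyl)-2,2,5a,7-tetramethyldecahydro-1-benzoxepine-3,7-diol | OC[C@H]1[C@]2(C)CC[C@H](O)C(C)(C)O[C@H]2CC[C@]1(C)O | intermediate
33 | 1-phenyl-1H-tetrazole-5-thiol | Sc1nnnn1-c1ccccc1 | starting material
34 | (3S,5aS,6S,7S,9aS)-2,2,5a,7-tetramethyl-6-{[(1-phenyl-1H-tetrazol-5-yl)sulfanyl]methyl}decahydro-1-benzoxepine-3,7-diol | c1ccccc1-n1nnnc1SC[C@H]1[C@]2(C)CC[C@H](O)C(C)(C)O[C@H]2CC[C@]1(C)O | intermediate
35 | (3S,5aS,6S,7S,9aS)-2,2,5a,7-tetramethyl-6-{[(1-phenyl-1H-tetrazol-5-yl)sulfonyl]methyl}decahydro-1-benzoxepine-3,7-diol | O=S(=O)(C[C@H]1[C@]2(C)CC[C@H](O)C(C)(C)O[C@H]2CC[C@]1(C)O)c1nnnn1-c1ccccc1 | intermediate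
36 | 1-phenyl-5-({[(3S,5aS,6S,7S,9aS)-2,2,5a,7-tetramethyl-3,7-bis(trimethylsilyloxy)decahydro-1-benzoxepin-6-yl]methyl}sulfonyl)-1H-tetrazole | O=S(=O)(C[C@H]1[C@]2(C)CC[C@H](O[Si](C)(C)C)C(C)(C)O[C@H]2CC[C@]1(C)O[Si](C)(C)C)c1nnnn1-c1ccccc1 | intermediate
37 | potassium α-sulfonyl carbanion of 36 | [K+].O=S(=O)([CH-][C@H]1[C@]2(C)CC[C@H](O[Si](C)(C)C)C(C)(C)O[C@H]2CC[C@]1(C)O[Si](C)(C)C)c1nnnn1-c1ccccc1 | intermediate (not isolated)
38 | (1S,4aR,7S,8aS)-7-[(4-methoxybenzyl)oxy]-1,4,4,6-tetramethyl-5-{(E)-2-[(3S,5aS,6S,7S,9aS)-2,2,5a,7-tetramethyl-3,7-bis(trimethylsilyloxy)decahydro-1-benzoxepin-6-yl]ethenyl}-1,2,3,4,4a,7,8,8a-octahydronaphthalen-1-ol | CC1=C(/C=C/[C@H]3[C@]4(C)CC[C@H](O[Si](C)(C)C)C(C)(C)O[C@H]4CC[C@]3(C)O[Si](C)(C)C)[C@@H]2[C@H](C[C@@H]1OCc5ccc(OC)cc5)[C@@](C)(O)CCC2(C)C | intermediate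
39 | (1S,4aR,7S,8aS)-7-[(4-methoxybenzyl)oxy]-1,4,4,6-tetramethyl-5-{2-[(3S,5aS,6S,7S,9aS)-2,2,5a,7-tetramethyl-3,7-bis(trimethylsilyloxy)decahydro-1-benzoxepin-6-yl]ethyl}-1,2,3,4,4a,7,8,8a-octahydronaphthalen-1-ol | CC1=C(CC[C@H]3[C@]4(C)CC[C@H](O[Si](C)(C)C)C(C)(C)O[C@H]4CC[C@]3(C)O[Si](C)(C)C)[C@@H]2[C@H](C[C@@H]1OCc5ccc(OC)cc5)[C@@](C)(O)CCC2(C)C | intermediate
40 | (1S,4aR,7S,8aS)-1,4,4,6-tetramethyl-5-{2-[(3S,5aS,6S,7S,9aS)-2,2,5a,7-tetramethyl-3,7-bis(trimethylsilyloxy)decahydro-1-benzoxepin-6-yl]ethyl}-1,2,3,4,4a,7,8,8a-octahydronaphthalene-1,7-diol | CC1=C(CC[C@H]3[C@]4(C)CC[C@H](O[Si](C)(C)C)C(C)(C)O[C@H]4CC[C@]3(C)O[Si](C)(C)C)[C@@H]2[C@H](C[C@@H]1O)[C@@](C)(O)CCC2(C)C | intermediate (not isolated)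
41 | (4aR,8S,8aS)-8-hydroxy-3,5,5,8-tetramethyl-4-{2-[(3S,5aS,6S,7S,9aS)-2,2,5a,7-tetramethyl-3,7-bis(trimethylsilyloxy)decahydro-1-benzoxepin-6-yl]ethyl}-4a,5,6,7,8,8a-hexahydronaphthalen-2(1H)-one | CC1=C(CC[C@H]3[C@]4(C)CC[C@H](O[Si](C)(C)C)C(C)(C)O[C@H]4CC[C@]3(C)O[Si](C)(C)C)[C@@H]2[C@H](CC1=O)[C@@](C)(O)CCC2(C)C | intermediate (not isolated)
42 | (4aR,8S,8aS)-4-{2-[(3S,5aS,6S,7S,9aS)-3,7-dihydroxy-2,2,5a,7-tetramethyldecahydro-1-benzoxepin-6-yl]ethyl}-8-hydroxy-3,5,5,8-tetramethyl-4a,5,6,7,8,8a-hexahydronaphthalen-2(1H)-one | CC1=C(CC[C@H]2[C@]3(C)CC[C@H](O)C(C)(C)O[C@H]3CC[C@]2(C)O)[C@@H]2[C@H](CC1=O)[C@@](C)(O)CCC2(C)C | target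

## Step count and risk

Total: 26 steps. Longest linear sequence: 18 steps (steps 2–16 and 24–26, from isovanillin 4). The left half (steps 17–23) and the enol ether (step 1) are side branches.

**Step 9 (key step).** The alkoxide may revert to ketone and alkenyl anion, or the [3,3] shift may stall, because bonding at the fully substituted CMe2 terminus is the most hindered variant of this rearrangement. Fallback: move the quaternary carbon out of the sigmatropic step. Ketone 13 is treated with prop-1-enylmagnesium bromide to give the propenyl carbinol F1, whose potassium alkoxide rearranges through a far less hindered CH(Me) terminus to the 4-methyl ketone F2 (mixture at C4). Dehydrogenation with IBX in DMSO gives the β-methyl enone F3, and conjugate addition of Me2CuLi installs the second methyl and returns ketone 19.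

**Step 5.** The masked o-benzoquinone may dimerise faster than it is trapped, since the methyl on its reacting terminus slows approach of the enol ether; the enol ether may also be consumed by solvolysis. Fallback: block the position para to the phenol with bromine. Phenol 7 is brominated (NBS) to the 4-bromophenol F4, whose masked o-benzoquinone F5 belongs to the class that resists dimerisation. Cycloaddition with 3 gives the 5-bromo adduct F6, and Bu3SnH with a radical initiator removes the vinylic bromine to return 9.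

**Step 15.** Capture of the tertiary radical by the small O2 molecule may show poor facial selectivity, and reduction of the alkene without oxygenation may compete. Fallback: deliver oxygen with a bulky reagent. OsO4 with N-methylmorpholine N-oxide dihydroxylates the 1,1-disubstituted alkene of 25 from the convex face to the diol F7. Tosylation of its primary hydroxyl gives F8, and LiEt3BH displaces the tosylate to leave the methyl group, returning 26.

**Step 19.** The tertiary cation may lose a proton (or the epoxonium ion may open without the deactivated 2,3-alkene) before the carbonate closes its six-membered ring. Fallback: accept the proton-loss termination and add the oxygen afterwards. Bis-epoxide 30 is cyclised with Me3SiOTf and a hindered pyridine base to the exocyclic alkene F9. A peracid epoxidises it from the equatorial face, away from the axial C5a methyl, to the spiro-epoxide F10. LiAlH4 opens the epoxide at its CH2 and cleaves the carbonate, returning triol 32.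

**Step 24.** Addition of the β-branched sulfonyl carbanion to the hindered aldehyde may be slow, leaving time for γ-deprotonation of the enal. Fallback: join the halves by sp3 alkylation. Enal 27 is reduced (NaBH4) to the allylic alcohol F11 and converted (CBr4, PPh3) into the allylic bromide F12. The lithiated sulfone from 36 is alkylated by F12 to give the sulfone F13, and reductive desulfonylation with SmI2 returns 39 directly, without an alkene to reduce.

## Further compounds

F1 | step 9 | (1S,2R,4S,7S)-6-(1,3-dioxolan-2-yl)-3,3-dimethoxy-7-[(4-methoxybenzyl)oxy]-1-methyl-2-(prop-1-en-1-yl)bicyclo[2.2.2]oct-5-en-2-ol (alkene geometry either) | C[C@]12C(C3OCCO3)=C[C@H](C[C@@H]1OCc4ccc(OC)cc4)C(OC)(OC)[C@@]2(O)C=CC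
F2 | step 9 | (4aS,7S,8aS)-5-(1,3-dioxolan-2-yl)-1,1-dimethoxy-7-[(4-methoxybenzyl)oxy]-4,6-dimethyl-3,4,4a,7,8,8a-hexahydronaphthalen-2(1H)-one (mixture at C4) | CC1=C(C3OCCO3)[C@@H]2[C@H](C[C@@H]1OCc4ccc(OC)cc4)C(OC)(OC)C(=O)CC2C
F3 | step 9 | (4aR,7S,8aS)-5-(1,3-dioxolan-2-yl)-1,1-dimethoxy-7-[(4-methoxybenzyl)oxy]-4,6-dimethyl-4a,7,8,8a-tetrahydronaphthalen-2(1H)-one | CC1=C(C3OCCO3)[C@@H]2[C@H](C[C@@H]1OCc4ccc(OC)cc4)C(OC)(OC)C(=O)C=C2C
F4 | step 5 | 4-bromo-3-(1,3-dioxolan-2-yl)-6-methoxy-2-methylphenol | COc1cc(Br)c(C2OCCO2)c(C)c1O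
F5 | step 5 | 4-bromo-3-(1,3-dioxolan-2-yl)-6,6-dimethoxy-2-methylcyclohexa-2,4-dien-1-one | O=C1C(C)=C(C2OCCO2)C(Br)=CC1(OC)OC
F6 | step 5 | 5-bromo derivative of 9 (racemic, relative configuration as 9) | C[C@]12C(C3OCCO3)=C(Br)[C@H](C[C@@H]1OCc4ccc(OC)cc4)C(OC)(OC)C2=O
F7 | step 15 | 1-(hydroxymethyl) analogue of 26 (1,1-diol pattern: tertiary OH and CH2OH at C1; tertiary OH cis to H8a) | CC1=C(C3OCCO3)[C@@H]2[C@H](C[C@@H]1OCc4ccc(OC)cc4)[C@@](CO)(O)CCC2(C)C
F8 | step 15 | primary 4-toluenesulfonate of F7 | CC1=C(C3OCCO3)[C@@H]2[C@H](C[C@@H]1OCc4ccc(OC)cc4)[C@@](COS(=O)(=O)c5ccc(C)cc5)(O)CCC2(C)C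
F9 | step 19 | tert-butyl {[(3S,5aS,9aS)-3-hydroxy-2,2,5a-trimethyl-7-methylidenedecahydro-1-benzoxepin-6-yl]methyl} carbonate (C6 configured as in 31) | CC(C)(C)OC(=O)OC[C@H]1[C@]2(C)CC[C@H](O)C(C)(C)O[C@H]2CCC1=C
F10 | step 19 | spiro-epoxide of F9 (epoxide oxygen equatorial, trans to the C5a methyl) | CC(C)(C)OC(=O)OC[C@H]1[C@]2(C)CC[C@H](O)C(C)(C)O[C@H]2CC[C@@]13CO3
F11 | step 24 | (1S,4aR,7S,8aS)-5-(hydroxymethyl)-7-[(4-methoxybenzyl)oxy]-1,4,4,6-tetramethyl-1,2,3,4,4a,7,8,8a-octahydronaphthalen-1-ol | CC1=C(CO)[C@@H]2[C@H](C[C@@H]1OCc3ccc(OC)cc3)[C@@](C)(O)CCC2(C)C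
F12 | step 24 | (1S,4aR,7S,8aS)-5-(bromomethyl)-7-[(4-methoxybenzyl)oxy]-1,4,4,6-tetramethyl-1,2,3,4,4a,7,8,8a-octahydronaphthalen-1-ol | CC1=C(CBr)[C@@H]2[C@H](C[C@@H]1OCc3ccc(OC)cc3)[C@@](C)(O)CCC2(C)C
F13 | step 24 | 39 bearing a (1-phenyl-1H-tetrazol-5-yl)sulfonyl group on the bridge carbon next to ring B (mixture at that carbon) | CC1=C(CC([C@H]5[C@]6(C)CC[C@H](O[Si](C)(C)C)C(C)(C)O[C@H]6CC[C@]5(C)O[Si](C)(C)C)S(=O)(=O)c7nnnn7-c8ccccc8)[C@@H]2[C@H](C[C@@H]1OCc4ccc(OC)cc4)[C@@](C)(O)CCC2(C)C
A1 | alternative 1 | decalone ketal (ring A ketone beside the ring-fusion CH) | O1CCOC12[C@]3(C)CCCC(=O)[C@H]3CCC2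
A2 | alternative 1 | trans-fused oxepanone ketal | O1CCOC12[C@]3(C)CCCC(=O)O[C@H]3CCC2
A3 | alternative 2 | tert-butyl (6S,7S,10S)-6,7:10,11-bis-epoxyhomofarnesoate | CC1(C)O[C@H]1CC[C@]2(C)O[C@H]2CC/C(C)=C/CC(=O)OC(C)(C)C
A4 | alternative 2 | oxepane-cyclohexane hydroxy lactone | O=C1C[C@H]2[C@]3(C)CC[C@H](O)C(C)(C)O[C@H]3CC[C@]2(C)O1
A5 | alternative 3 | silyloxy diene/vinyl ketone triene carrying the protected left half | CC(C)(C)[Si](C)(C)O/C=C(C)/C(CC[C@H]1[C@]2(C)CC[C@H](O[Si](C)(C)C(C)(C)C)C(C)(C)O[C@H]2CC[C@]1(C)O[Si](C)(C)C)=C/C(C)(C)CCC(=O)C=C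
A6 | alternative 3 | cis-fused cycloadduct (ring C allylic silyl ether, ring D ketone) | CC1=C(CC[C@H]2[C@]3(C)CC[C@H](O[Si](C)(C)C(C)(C)C)C(C)(C)O[C@H]3CC[C@]2(C)O[Si](C)(C)C)[C@@H]2[C@H](C[C@H]1O[Si](C)(C)C(C)(C)C)C(=O)CCC2(C)C
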